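## The problem

Compound 19 is an achiral tetramer of phloroglucinol-type rings joined only by three diaryl ether bonds: ring A (2,4,6-trihydroxyphenoxy), ring B, ring C and ring D (3,4,5-trihydroxyphenoxy). Ring B carries O–ring A at C1, O–ring C at C2 and hydroxyls at C3 and C5; ring C carries O–ring B at C1, O–ring D at C4 and hydroxyls at C3 and C5. There is no stereocentre, so nothing in the molecule can direct anything else, and every selectivity question is regiochemical. Each ether oxygen sits on at least one carbon flanked by two further oxygen substituents (C1 of ring A, C2 of ring B, C4 of ring C), so a copper coupling fails wherever the crowded carbon would have to carry the halide. Rings A, C and D are symmetrical and their oxygen patterns can be bought. Ring B is the exception: its four oxygens have four different roles and three of them are contiguous. Ten free phenols on rings as nucleophilic as phloroglucinol, and as oxidisable as pyrogallol in ring D, cannot be carried through the route. They must be masked by groups that survive organolithiums, 110 °C and copper with base, and that leave without forming carbocations, which the rings would capture at carbon. The feature that opens the route is that the C2 and C5 oxygens of ring B are para, with C1 (aryloxy) and C3 (oxygen) flanking C2 and with C4 and C6 unsubstituted. This is the pattern that a 3-aryloxy-4-hydroxy-4-(1-alkoxyvinyl)cyclobutenone gives on thermal ring expansion, and in such a precursor the crowded ring A–O bond is only the ester bond of a vinylogous acid.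

## Retrosynthesis

**19 from 18.** Only the ten O–CH3 bonds are cut. Methyl is preferred to benzyl or alkoxymethyl because all ten positions can carry it through vinyllithium chemistry, the thermolysis and the copper couplings. It also leaves as bromomethane and not as a cation that rings A–D would trap at carbon. Compound 18 has the complete skeleton; the forward step must cleave ten ethers and spare the three diaryl ether bonds.

**18 from 14 and 17.** The bond between the C2 oxygen of ring B and C1 of ring C is cut, with the oxygen kept on ring B. C1 of ring C is the only ether carbon in the molecule with two ortho hydrogens, so bromide 17 is unhindered. Either neighbouring cut would put the halide between two methoxy groups. The molecule falls into two two-ring halves. The forward reaction must arylate a phenol that has two ortho substituents.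

**17 from 15 and 16.** The ring C–O–ring D bond is cut at C1 of ring D, so that the crowded ring C again supplies the oxygen (phenol 15) and the uncrowded ring D supplies the carbon (boronic acid 16). Both are commercial. The forward reaction must form a diaryl ether at room temperature and leave the aryl bromide untouched.

**14 from 13.** The O–CH3 bond at C5 of ring B is cut, which gives hydroquinone 13. Its two hydroxyls differ sharply: the C5 hydroxyl has two ortho hydrogens, and the C2 hydroxyl lies between a methoxy and an aryloxy group. The forward step must alkylate only the exposed one.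

**13 from 10.** The C4–C5 bond of ring B is cut and the ring is traced back through a dienylketene to the four-membered ring of 10. This cut is preferred to any functionalisation of a preformed arene because every oxygen of ring B enters with its role already assigned. Those roles are the aryloxy oxygen, the methoxy oxygen and two hydroxyls distinguished by their surroundings. The precursor has one ring fewer and no aromatic ring B. The forward reaction must open the cyclobutenone and reclose six carbons in one sense only.

**10 from 7 and 8.** The bond between the carbinol carbon of 10 and the vinyl carbon is cut. Methyl vinyl ether 8 supplies C3 and C4 of ring B as its α-lithio derivative 9. The forward addition must choose the ketone-like carbonyl of dione 7 and not the vinylogous ester carbonyl or C3.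

**7 from 5 and 6.** The ring A–O bond is cut. In the target it joins two aromatic carbons, each with two ortho oxygen substituents. Here it is the acyl–oxygen bond of a vinylogous ester, formed from phenol 6 and chloride 5 at an sp2 carbon with no ortho neighbours. This is the main simplification of the plan.

**5 from 1 through 4 and 3.** These are functional-group changes only: chloride 5 from vinylogous acid 4, acid 4 from isopropyl ester 3, and 3 from commercial squarate 1 by removal of one alkoxy group through hydride reduction and acid treatment.

## Roads not taken

**Alternative 1:** Both ether bonds of ring C (O–C1 and C4–O) are cut and ring C becomes a para-dichloride linchpin. 2,5-Dichloro-1,3-dimethoxybenzene A1 would be bound to a cyclopentadienylruthenium cation (divalent ruthenium) as the salt [CpRu(arene)]PF6 A2. The phenoxide of 14 should displace the chloride at C1 of ring C, and the phenoxide of 3,4,5-trimethoxyphenol A3 the chloride at C4. Irradiation in acetonitrile would then release the decamethyl ether A4, which is the same compound as 18.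
- Merits: substitution on the cationic arene runs near room temperature, is indifferent to the electron-rich ring, and makes both ring C ethers from one cheap symmetrical arene. For joining the two halves it is more convergent and milder than steps 8 and 9, and in that respect it is the better reaction.
- Weak points: the second substitution must occur at a carbon between two methoxy groups, on a ring that the first aryloxy group has made less electrophilic. Methoxide can also leave from such a complex, so ether exchange threatens. Ruthenium is stoichiometric and costs a complexation and a decomplexation. Above all it presupposes 14 and so does nothing for ring B.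
- Comparison: against the gain in convergence the chosen plan sets catalytic copper and two coupling partners whose reacting sites are unambiguous. Its strategy-carrying step is also spent on the one ring that cannot be bought.

**Alternative 2:** The C2–C3 and C1–C6 bonds of ring C are cut, the reverse of a Danheiser benzannulation. Heating 3-ethoxy-4-(3,4,5-trimethoxyphenoxy)cyclobut-2-en-1-one A5 with the ethynyl ether A6 of phenol 14 should open A5 to a vinylketene and add it across the ynol ether. The adduct should then reopen and reclose to A7, in which ring C carries a C3 hydroxyl and a C5 ethyl ether.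
- Merits: both crowded ethers of ring C exist before the ring does, so no metal-mediated C–O coupling is needed on that side. The polarity of the ynol ether fixes the regiochemistry. Not having to arylate the hindered oxygen of 14 is a real advantage over step 9.
- Weak points: A6 must still be made from 14, in two further steps, and ynol ethers of hindered electron-rich phenols are delicate. A5 has no short preparation, and a 4-aryloxycyclobutenone is untested in this annulation. The ring being built is the symmetrical one, whose pattern is on sale as 15.
- Comparison: the chosen plan is shorter and uses its pericyclic ring synthesis on the unsymmetrical ring. It must accept one copper coupling at a hindered phenol in return.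

**Alternative 3:** The C1–C2 bond of ring A is cut. The ring B–C–D phenol A8 would be O-alkylated to the methyl 6-aryloxy-3,5-dioxohexanoate A9. Its polyanion should attack the ester carbon through C6 and the resulting triketone should enolise to A10, the heptamethyl ether with ring A as the free triol.
- Merits: the crowded ring A–O bond is made as a plain alkylation at an sp3 carbon, at least as good a solution for that bond as step 4. Ring A arrives unprotected, which spares three demethylations.
- Weak points: the carbanion needed is at C6, the least acidic position of the chain, and 3,5-dioxo esters normally close through oxygen to 4-hydroxy-2-pyrones. The free aryloxyphloroglucinol forms in strong base, where it is readily oxidised. The route is linear, with the least certain step last. A8 demands a ring B with three differently treated oxygens, so the ring B problem is moved, not solved.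
- Comparison: the chosen plan sets against the spared demethylations a convergent route in which a single step settles both the crowded ether and the oxygen pattern of ring B.

Key step: step 6

Remark: 19 is achiral; the only stereocentres on the route (in 2 and 10) are formed as racemates and destroyed again, so the SMILES of 2 and 10 show one enantiomer of a racemate.

## Route

Step 1
Reactants: 1 diisopropyl squarate
Product: 3 3-isopropoxycyclobut-3-ene-1,2-dione, via 4-hydroxy-2,3-diisopropoxycyclobut-2-en-1-one 2 (not isolated)
Conditions: LiAlH(OtBu)3, THF, −78 → −20 °C; then conc. HCl, CH2Cl2, rt (crude 2 carried on)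
Reagents that add atoms: water, O (its oxygen becomes the new carbonyl oxygen of 3; the hydroxyl of 2 leaves as water)
Why: The bulky hydride should add once to one of the two equivalent carbonyls of 1 (1,2-reduction of a vinylogous ester) and stop at allylic alcohol 2; acid then ionises the hydroxyl to an alkoxy-stabilised cyclobutenyl cation that takes up water at the distal alkoxy carbon and loses propan-2-ol, the known reduction–hydrolysis route to monoalkoxycyclobutenediones. The stereocentre of 2 is racemic and disappears in 3.

Step 2
Reactants: 3 3-isopropoxycyclobut-3-ene-1,2-dione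
Product: 4 3-hydroxycyclobut-3-ene-1,2-dione (semisquaric acid)
Conditions: 2 M aq. HCl, THF, rt; evaporation
Reagents that add atoms: water, O
Why: Acid-catalysed hydrolysis of a vinylogous ester by addition–elimination at C3; the product is a strong, water-soluble vinylogous acid that is stable to aqueous HCl and should be isolable by evaporation.

Step 3
Reactants: 4 3-hydroxycyclobut-3-ene-1,2-dione
Product: 5 3-chlorocyclobut-3-ene-1,2-dione
Conditions: (COCl)2, DMF (cat.), CH2Cl2, 0 °C → rt; volatiles removed
Reagents that add atoms: oxalyl chloride, ClC(=O)C(Cl)=O
Why: Chlorination of a vinylogous carboxylic acid through the chloroiminium species from DMF and oxalyl chloride, the reaction type that converts squaric acid into its dichloride; only gases form beside 5.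

Step 4
Reactants: 5 3-chlorocyclobut-3-ene-1,2-dione; 6 2,4,6-trimethoxyphenol
Product: 7 3-(2,4,6-trimethoxyphenoxy)cyclobut-3-ene-1,2-dione
Conditions: 2,6-lutidine, CH2Cl2, −40 → 0 °C
Reagents that add atoms: none
Why: Acylation of a phenol by a vinylogous acid chloride (addition–elimination at C3): the electrophilic carbon has no ortho substituents, so the two methoxy groups flanking the oxygen of 6 should be tolerated, and the hindered pyridine takes up HCl without adding to the dione. This forms the ring A–O bond, the most crowded ether of the target, before ring B exists.

Step 5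
Reactants: 7 3-(2,4,6-trimethoxyphenoxy)cyclobut-3-ene-1,2-dione; 8 methyl vinyl ether
Product: 10 4-hydroxy-4-(1-methoxyethenyl)-3-(2,4,6-trimethoxyphenoxy)cyclobut-2-en-1-one (racemic), via (1-methoxyethenyl)lithium 9 (not isolated)
Conditions: 8 (excess), t-BuLi, THF, −78 → 0 °C; then 7, THF, −78 °C; sat. aq. NH4Cl, −78 °C
Reagents that add atoms: none
Why: α-Lithiation of an alkyl vinyl ether by t-BuLi and 1,2-addition of the vinyllithium to a cyclobutenedione at −78 °C is the standard entry to 4-hydroxycyclobutenones; attack should occur at the carbonyl next to the aryloxy-bearing carbon, because the other carbonyl is deactivated as a vinylogous ester. The quaternary carbinol centre forms as a racemate and is lost in step 6; the cold buffered quench should leave the enol ether intact.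

Step 6
Reactants: 10 4-hydroxy-4-(1-methoxyethenyl)-3-(2,4,6-trimethoxyphenoxy)cyclobut-2-en-1-one
Product: 13 2-methoxy-6-(2,4,6-trimethoxyphenoxy)benzene-1,4-diol, via dienylketene 11 (not isolated), via cyclohexa-2,4-dienone 12 (not isolated)
Conditions: toluene (degassed), 110 °C, Ar
Reagents that add atoms: none
Why: This is the Moore rearrangement of a 4-alkenyl-4-hydroxycyclobutenone, a known thermal reaction of this substrate class. Conrotatory 4-electron opening of the C1–C4 bond of 10 should give the (Z)-dienylketene 11; the hydroxyl, as the stronger donor, rotates outward, which places the methoxyvinyl group on the same side as the ketene. Ring B then closes by a thermal disrotatory 6-electron electrocyclisation in which the ketene carbon bonds to the vinyl CH2 (the C4–C5 bond of ring B) to give dienone 12, and enolisation to the aromatic hydroquinone 13 makes the sequence irreversible. No stereocentre is formed, and the one in 10 is lost on ring opening. The selectivity needed is constitutional and torquoselective: the connectivity of 10 fixes the four oxygens (ketone carbon to C5, carbinol carbon to C2, aryloxy carbon to C1, methoxy-bearing vinyl carbon to C3), and outward rotation of the hydroxyl keeps it from trapping the ketene as a butenolide. Oxygen is excluded because 13 is an electron-rich hydroquinone.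

Step 7
Reactants: 13 2-methoxy-6-(2,4,6-trimethoxyphenoxy)benzene-1,4-diol
Product: 14 2,4-dimethoxy-6-(2,4,6-trimethoxyphenoxy)phenol
Conditions: MeI (1.05 equiv), K2CO3 (1.1 equiv), acetone (degassed), 0 °C → rt, Ar
Reagents that add atoms: iodomethane, CI
Why: Williamson monoalkylation with one equivalent of MeI: the C4 hydroxyl of 13 (C5 of ring B) has two ortho hydrogens and two meta oxygen substituents, so it should be both the more accessible and the more acidic one, whereas the C1 hydroxyl is shielded by methoxy and aryloxy groups. Oxygen is excluded because the hydroquinone anion is easily oxidised.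

Step 8
Reactants: 15 4-bromo-2,6-dimethoxyphenol; 16 (3,4,5-trimethoxyphenyl)boronic acid
Product: 17 5-bromo-1,3-dimethoxy-2-(3,4,5-trimethoxyphenoxy)benzene
Conditions: Cu(OAc)2 (20 mol %), pyridine, 4 Å molecular sieves, CH2Cl2, O2 (1 atm), rt
Reagents that add atoms: none
Why: Chan–Lam coupling: the phenoxide of 15 and the aryl group of 16 meet on copper, the ether leaves by reductive elimination from a high-valent copper aryl phenoxide, and dioxygen returns copper to the divalent state. At room temperature copper should not insert into the C–Br bond, so the bromide survives for step 9; the hindered partner is the nucleophile and the boronic acid is unhindered.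

Step 9
Reactants: 14 2,4-dimethoxy-6-(2,4,6-trimethoxyphenoxy)phenol; 17 5-bromo-1,3-dimethoxy-2-(3,4,5-trimethoxyphenoxy)benzene
Product: 18 2-[3,5-dimethoxy-4-(3,4,5-trimethoxyphenoxy)phenoxy]-1,5-dimethoxy-3-(2,4,6-trimethoxyphenoxy)benzene
Conditions: CuI (10 mol %), picolinic acid (20 mol %), K3PO4, DMSO, 90 °C, Ar
Reagents that add atoms: none
Why: Ullmann-type diaryl ether synthesis with monovalent copper and picolinic acid as ligand, a catalyst system that accepts phenols with two ortho substituents; the bromide of 17 has two ortho hydrogens. 14 offers a single free hydroxyl, so only the ring B–O–ring C bond can form.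

Step 10
Reactants: 18 2-[3,5-dimethoxy-4-(3,4,5-trimethoxyphenoxy)phenoxy]-1,5-dimethoxy-3-(2,4,6-trimethoxyphenoxy)benzene
Product: 19 2-{2-[3,5-dihydroxy-4-(3,4,5-trihydroxyphenoxy)phenoxy]-3,5-dihydroxyphenoxy}benzene-1,3,5-triol
Conditions: BBr3 (20 equiv), CH2Cl2, −78 °C → rt, Ar; then degassed H2O, 0 °C
Reagents that add atoms: none
Why: Cleavage of aryl methyl ethers by BBr3: boron binds each methoxy oxygen and bromide removes the methyl group by SN2 displacement, so the three diaryl ether bonds, which have no sp3 carbon, should stay intact and no carbocation is released onto the nucleophilic rings. Degassed work-up protects the pyrogallol-type ring D; the product has no stereocentre.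

## Compound list

1 | diisopropyl squarate (3,4-diisopropoxycyclobut-3-ene-1,2-dione) | CC(C)OC1=C(OC(C)C)C(=O)C1=O | starting material
2 | 4-hydroxy-2,3-diisopropoxycyclobut-2-en-1-one (racemic, one enantiomer drawn; not isolated) | CC(C)OC1=C(OC(C)C)[C@@H](O)C1=O | intermediate
3 | 3-isopropoxycyclobut-3-ene-1,2-dione | CC(C)OC1=CC(=O)C1=O | intermediate
4 | 3-hydroxycyclobut-3-ene-1,2-dione (semisquaric acid) | OC1=CC(=O)C1=O | intermediate
5 | 3-chlorocyclobut-3-ene-1,2-dione | ClC1=CC(=O)C1=O | intermediate
6 | 2,4,6-trimethoxyphenol | COc1cc(OC)c(O)c(OC)c1 | starting material
7 | 3-(2,4,6-trimethoxyphenoxy)cyclobut-3-ene-1,2-dione | COc1cc(OC)c(OC2=CC(=O)C2=O)c(OC)c1 | intermediate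
8 | methyl vinyl ether | COC=C | starting material
9 | (1-methoxyethenyl)lithium (not isolated) | [Li]C(=C)OC | intermediate
10 | 4-hydroxy-4-(1-methoxyethenyl)-3-(2,4,6-trimethoxyphenoxy)cyclobut-2-en-1-one (racemic, one enantiomer drawn) | COC(=C)[C@@]1(O)C(Oc2c(OC)cc(OC)cc2OC)=CC1=O | intermediate
11 | (3Z)-4-hydroxy-5-methoxy-3-(2,4,6-trimethoxyphenoxy)hexa-1,3,5-trien-1-one (dienylketene; not isolated) | O=C=C\C(Oc1c(OC)cc(OC)cc1OC)=C(\O)C(=C)OC | intermediate
12 | 4-hydroxy-5-methoxy-3-(2,4,6-trimethoxyphenoxy)cyclohexa-2,4-dien-1-one (not isolated) | O=C1C=C(Oc2c(OC)cc(OC)cc2OC)C(O)=C(OC)C1 | intermediate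
13 | 2-methoxy-6-(2,4,6-trimethoxyphenoxy)benzene-1,4-diol (rings A and B) | COc1cc(O)cc(Oc2c(OC)cc(OC)cc2OC)c1O | intermediate
14 | 2,4-dimethoxy-6-(2,4,6-trimethoxyphenoxy)phenol | COc1cc(OC)c(O)c(Oc2c(OC)cc(OC)cc2OC)c1 | intermediate
15 | 4-bromo-2,6-dimethoxyphenol | COc1cc(Br)cc(OC)c1O | starting material
16 | (3,4,5-trimethoxyphenyl)boronic acid | COc1cc(B(O)O)cc(OC)c1OC | starting material
17 | 5-bromo-1,3-dimethoxy-2-(3,4,5-trimethoxyphenoxy)benzene (rings C and D) | COc1cc(Br)cc(OC)c1Oc1cc(OC)c(OC)c(OC)c1 | intermediate
18 | 2-[3,5-dimethoxy-4-(3,4,5-trimethoxyphenoxy)phenoxy]-1,5-dimethoxy-3-(2,4,6-trimethoxyphenoxy)benzene (decamethyl ether of the target) | COc1cc(OC)c(Oc2cc(OC)cc(OC)c2Oc2cc(OC)c(Oc3cc(OC)c(OC)c(OC)c3)c(OC)c2)c(OC)c1 | intermediate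
19 | 2-{2-[3,5-dihydroxy-4-(3,4,5-trihydroxyphenoxy)phenoxy]-3,5-dihydroxyphenoxy}benzene-1,3,5-triol (CNP0018314.0) | Oc1cc(O)c(Oc2cc(O)cc(O)c2Oc2cc(O)c(Oc3cc(O)c(O)c(O)c3)c(O)c2)c(O)c1 | target

## Step count and least certain steps

Total step count: 10. Longest linear sequence: 9 steps (steps 1–7, 9 and 10, from 1 to 19); step 8 is a one-step branch.

**Step 6 (key step).** The most likely trouble is oxidation of the electron-rich hydroquinone by traces of oxygen at 110 °C or during isolation, so that hydroquinone and quinone are obtained side by side. Less likely is partial inward rotation of the hydroxyl and capture of the ketene as a butenolide. Fallback, from 10 back to 13: the higher oxidation level is accepted. 10 is heated as before and the crude mixture is stirred with Ag2O, so that all material is collected as 2-methoxy-6-(2,4,6-trimethoxyphenoxy)cyclohexa-2,5-diene-1,4-dione F1, a quinone that can be purified and stored. F1 is reduced with aqueous Na2S2O4 to 13 just before step 7.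

**Step 5.** The addition may lose chemoselectivity. An aryloxide is a far better leaving group than the alkoxides for which this addition is established, so attack at C3 with expulsion of the aryloxide may compete. Attack at the vinylogous ester carbonyl would lead after rearrangement to a 1,2,4,5-oxygenated ring. Fallback, from 6 back to 13: the four-membered ring is given up for this fragment and the ring A–O bond is made on a haloquinone. Purchased 3-bromo-4-hydroxy-5-methoxybenzaldehyde F2 would undergo Dakin oxidation (H2O2, NaOH) to 2-bromo-6-methoxybenzene-1,4-diol F3, and FeCl3 would oxidise this to 2-bromo-6-methoxycyclohexa-2,5-diene-1,4-dione F4. Phenol 6 with K2CO3 in MeCN at 0 °C should replace bromide by addition–elimination to give quinone F1, and Na2S2O4 reduces it to 13.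

**Step 7.** Methylation may occur twice or at the shielded hydroxyl, and the hydroquinone anion may autoxidise; the steric and acidity arguments favour the wanted site but do not guarantee it. Fallback, from 10 back to 14: the two oxygens are told apart before ring B exists. The tertiary hydroxyl of 10 is silylated (TBSOTf, 2,6-lutidine, CH2Cl2, −78 °C) to 4-[tert-butyl(dimethyl)silyl]oxy-4-(1-methoxyethenyl)-3-(2,4,6-trimethoxyphenoxy)cyclobut-2-en-1-one F5. Thermolysis as in step 6 should give 4-[tert-butyl(dimethyl)silyl]oxy-3-methoxy-5-(2,4,6-trimethoxyphenoxy)phenol F6, in which only the C5 hydroxyl of ring B is free. MeI and K2CO3 give tert-butyl[2,4-dimethoxy-6-(2,4,6-trimethoxyphenoxy)phenoxy]dimethylsilane F7, and Bu4NF gives 14. The silyl ether also blocks the butenolide pathway of step 6.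

**Step 9.** The doubly ortho-substituted, electron-rich phenoxide may exchange onto copper too slowly, so that protodebromination of 17 and oxidative decay of 14 compete at 90 °C. Fallback, from 17 back to 18: the coupling is changed from a substitutive to an oxidative one. 17 is converted (n-BuLi, THF, −78 °C; B(OiPr)3; aq. HCl) into [3,5-dimethoxy-4-(3,4,5-trimethoxyphenoxy)phenyl]boronic acid F8, which is joined to 14 under the room-temperature conditions of step 8 to give 18.

**Step 10.** Cleavage of ten ethers may stop short, giving partly methylated congeners that are hard to separate from a very polar decaphenol, and ring D may oxidise during isolation. Fallback, from 18 back to 19: after the BBr3 treatment the crude polyphenol is not purified but acetylated (Ac2O, pyridine) to the decaacetate of 19 F9, which can be purified on silica. Acidic methanolysis (HCl in MeOH, Ar) then releases 19.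

Further compounds

F1 | step 6 | 2-methoxy-6-(2,4,6-trimethoxyphenoxy)cyclohexa-2,5-diene-1,4-dione | COC1=CC(=O)C=C(Oc2c(OC)cc(OC)cc2OC)C1=O
F2 | step 5 | 3-bromo-4-hydroxy-5-methoxybenzaldehyde (5-bromovanillin, purchased) | COc1cc(C=O)cc(Br)c1O
F3 | step 5 | 2-bromo-6-methoxybenzene-1,4-diol | COc1cc(O)cc(Br)c1O
F4 | step 5 | 2-bromo-6-methoxycyclohexa-2,5-diene-1,4-dione | COC1=CC(=O)C=C(Br)C1=O
F5 | step 7 | 4-[tert-butyl(dimethyl)silyl]oxy-4-(1-methoxyethenyl)-3-(2,4,6-trimethoxyphenoxy)cyclobut-2-en-1-one (racemic, one enantiomer drawn) | COC(=C)[C@@]1(O[Si](C)(C)C(C)(C)C)C(Oc2c(OC)cc(OC)cc2OC)=CC1=O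
F6 | step 7 | 4-[tert-butyl(dimethyl)silyl]oxy-3-methoxy-5-(2,4,6-trimethoxyphenoxy)phenol | COc1cc(O)cc(Oc2c(OC)cc(OC)cc2OC)c1O[Si](C)(C)C(C)(C)C
F7 | step 7 | tert-butyl[2,4-dimethoxy-6-(2,4,6-trimethoxyphenoxy)phenoxy]dimethylsilane | COc1cc(OC)cc(Oc2c(OC)cc(OC)cc2OC)c1O[Si](C)(C)C(C)(C)C
F8 | step 9 | [3,5-dimethoxy-4-(3,4,5-trimethoxyphenoxy)phenyl]boronic acid | COc1cc(B(O)O)cc(OC)c1Oc1cc(OC)c(OC)c(OC)c1
F9 | step 10 | decaacetate of 19 | CC(=O)Oc1cc(OC(C)=O)c(Oc2cc(OC(C)=O)cc(OC(C)=O)c2Oc2cc(OC(C)=O)c(Oc3cc(OC(C)=O)c(OC(C)=O)c(OC(C)=O)c3)c(OC(C)=O)c2)c(OC(C)=O)c1
A1 | alternative 1 | 2,5-dichloro-1,3-dimethoxybenzene | COc1cc(Cl)cc(OC)c1Cl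
A2 | alternative 1 | (cyclopentadienyl)(2,5-dichloro-1,3-dimethoxybenzene)ruthenium hexafluorophosphate, [CpRu(arene)]PF6 | COc1cc(Cl)cc(OC)c1Cl.[cH-]1cccc1.[Ru+2].F[P-](F)(F)(F)(F)F
A3 | alternative 1 | 3,4,5-trimethoxyphenol | COc1cc(O)cc(OC)c1OC
A4 | alternative 1 | decamethyl ether of the target (same compound as 18) | COc1cc(OC)c(Oc2cc(OC)cc(OC)c2Oc2cc(OC)c(Oc3cc(OC)c(OC)c(OC)c3)c(OC)c2)c(OC)c1
A5 | alternative 2 | 3-ethoxy-4-(3,4,5-trimethoxyphenoxy)cyclobut-2-en-1-one (racemic, one enantiomer drawn) | CCOC1=CC(=O)[C@H]1Oc1cc(OC)c(OC)c(OC)c1
A6 | alternative 2 | 2-(ethynyloxy)-1,5-dimethoxy-3-(2,4,6-trimethoxyphenoxy)benzene | C#COc1c(OC)cc(OC)cc1Oc1c(OC)cc(OC)cc1OC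
A7 | alternative 2 | 3-ethoxy-2-(3,4,5-trimethoxyphenoxy)-5-[2,4-dimethoxy-6-(2,4,6-trimethoxyphenoxy)phenoxy]phenol | COc1cc(OC)c(Oc2cc(OC)cc(OC)c2Oc2cc(O)c(Oc3cc(OC)c(OC)c(OC)c3)c(OCC)c2)c(OC)c1
A8 | alternative 3 | 2-[3,5-dimethoxy-4-(3,4,5-trimethoxyphenoxy)phenoxy]-3,5-dimethoxyphenol | Oc1cc(OC)cc(OC)c1Oc1cc(OC)c(Oc2cc(OC)c(OC)c(OC)c2)c(OC)c1
A9 | alternative 3 | methyl 6-{2-[3,5-dimethoxy-4-(3,4,5-trimethoxyphenoxy)phenoxy]-3,5-dimethoxyphenoxy}-3,5-dioxohexanoate | COC(=O)CC(=O)CC(=O)COc1cc(OC)cc(OC)c1Oc1cc(OC)c(Oc2cc(OC)c(OC)c(OC)c2)c(OC)c1
A10 | alternative 3 | 2-{2-[3,5-dimethoxy-4-(3,4,5-trimethoxyphenoxy)phenoxy]-3,5-dimethoxyphenoxy}benzene-1,3,5-triol | Oc1cc(O)c(Oc2cc(OC)cc(OC)c2Oc2cc(OC)c(Oc3cc(OC)c(OC)c(OC)c3)c(OC)c2)c(O)c1
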